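**Retrosynthetic overview**
1. Target ⇒ 3-(aryloxy)salicylic acid: both ring B bromines arrive last, by bromination para to OH and ipso-bromodecarboxylation ortho to OH.
2. Ring B salicylate ⇒ key C–C bond: intermolecular Mukaiyama aldol between the terminal carbon of a 4-aryloxy-1,3-bis(silyloxy)diene and 1,1,3,3-tetramethoxypropane, then ring closure and aromatisation (formal [3+3]).
3. Diene ⇒ methyl 4-aryloxyacetoacetate ⇒ crossed Claisen condensation of methyl acetate with a methyl aryloxyacetate.
4. Aryloxyacetate ⇒ O-alkylation of 2,3,4-tribromo-6-methoxyphenol, made by tribromination of guaiacol; the diaryl ether oxygen is carried through from the start.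
5. Ring order: ring A is bought as guaiacol and fully brominated first; ring B is built de novo last.

Assumption: the target has no stereogenic element, so it is one achiral compound and needs no enantiocontrol. Double-bond geometry in the enolate and silyl enol ether intermediates is uncontrolled and irrelevant, because all of those carbons end up in aromatic ring B.

**Route**

Step 1
Reactants: 1 guaiacol (2-methoxyphenol)
Product: 2 2,3,4-tribromo-6-methoxyphenol
Conditions: Br2 (3.05 equiv), AcOH, 15 → 50 °C
Reagents that add atoms: bromine, BrBr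
Why: Electrophilic aromatic bromination in which OH directs the first two bromines para and ortho to itself and the third enters para to OMe, while the last C–H (ortho to OMe on a ring now carrying three Br) is too deactivated to react at this stoichiometry.

Step 2
Reactants: 2 2,3,4-tribromo-6-methoxyphenol; 3 methyl bromoacetate
Product: 4 methyl 2-(2,3,4-tribromo-6-methoxyphenoxy)acetate
Conditions: K2CO3 (1.5 equiv), DMF, 50 °C
Reagents that add atoms: none
Why: Williamson ether synthesis (SN2), in which the acidic hindered phenol is fully ionised by K2CO3 and the unhindered, activated α-bromo ester alkylates it cleanly on oxygen.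

Step 3
Reactants: 4 methyl 2-(2,3,4-tribromo-6-methoxyphenoxy)acetate; 5 methyl acetate
Product: 8 methyl 3-oxo-4-(2,3,4-tribromo-6-methoxyphenoxy)butanoate, via lithium enolate of methyl acetate 6 (not isolated), via chelated lithium enolate of the keto ester 7 (not isolated)
Conditions: LiN(iPr)2 (2.2 equiv), 5 (2.3 equiv), THF, −78 °C, 30 min; then 4, −78 → −40 °C; 1 M HCl quench
Reagents that add atoms: none
Why: Crossed Claisen condensation in which the preformed enolate 6 (no free amide base left to touch the bromoarene) adds to the activated α-aryloxy ester, and methoxide loss followed by irreversible deprotonation to 7 drives the reaction and prevents double addition.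

Step 4
Reactants: 8 methyl 3-oxo-4-(2,3,4-tribromo-6-methoxyphenoxy)butanoate
Product: 9 methyl (2Z)-4-(2,3,4-tribromo-6-methoxyphenoxy)-3-(trimethylsilyloxy)but-2-enoate
Conditions: Me3SiCl (1.5 equiv), NEt3 (1.6 equiv), toluene, 20 °C, 48 h; filter, concentrate, use crude
Reagents that add atoms: chlorotrimethylsilane, C[Si](C)(C)Cl
Why: Soft enolisation and O-silylation of the β-keto ester gives the conjugated β-silyloxy enoate, the standard first stage of a Chan-type diene synthesis.

Step 5
Reactants: 9 methyl (2Z)-4-(2,3,4-tribromo-6-methoxyphenoxy)-3-(trimethylsilyloxy)but-2-enoate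
Product: 11 (1E,3E)-1-methoxy-4-(2,3,4-tribromo-6-methoxyphenoxy)-1,3-bis(trimethylsilyloxy)buta-1,3-diene, via lithium dienolate 10 (not isolated)
Conditions: LiN(iPr)2 (1.05 equiv), THF, −78 °C, 30 min; then Me3SiCl (1.2 equiv), −78 → 20 °C; hexane, filter under argon, use crude
Reagents that add atoms: chlorotrimethylsilane, C[Si](C)(C)Cl
Why: Kinetic γ-deprotonation of the vinylogous ester is far faster than metalation of the bromoarene with one equivalent of base at −78 °C, and O-silylation of dienolate 10 gives the 1,3-bis(silyl enol ether).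

Step 6
Reactants: 11 (1E,3E)-1-methoxy-4-(2,3,4-tribromo-6-methoxyphenoxy)-1,3-bis(trimethylsilyloxy)buta-1,3-diene; 12 1,1,3,3-tetramethoxypropane
Product: 14 methyl 2-hydroxy-3-(2,3,4-tribromo-6-methoxyphenoxy)benzoate, via open-chain aldol adduct 13 (not isolated)
Conditions: Me3SiOTf (0.1 equiv), CH2Cl2, −78 → 20 °C, 14 h; then 10% aq HCl
Reagents that add atoms: none
Why: Formal [3+3] cyclocondensation in which the Lewis acid ionises the acetal, the terminal diene carbon adds in an intermolecular Mukaiyama aldol reaction to give 13, the remaining silyl enol ether closes onto the second acetal carbon, and loss of two methanol aromatises the ring; the symmetric three-carbon electrophile leaves no regiochemical question and the two transient stereocentres of 13 are destroyed.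

Step 7
Reactants: 14 methyl 2-hydroxy-3-(2,3,4-tribromo-6-methoxyphenoxy)benzoate
Product: 16 2-hydroxy-3-(2,3,4-tribromo-6-methoxyphenoxy)benzoic acid, via disodium salicylate salt 15 (not isolated)
Conditions: NaOH (4 equiv), THF/MeOH/H2O, 60 °C; then 2 M HCl to pH 1
Reagents that add atoms: sodium hydroxide, [Na+].[OH-]
Why: Ester saponification (acyl–oxygen cleavage by hydroxide), which aryl bromides, the diaryl ether and the methyl ether all survive.

Step 8
Reactants: 16 2-hydroxy-3-(2,3,4-tribromo-6-methoxyphenoxy)benzoic acid
Product: 18 2,4-dibromo-6-(2,3,4-tribromo-6-methoxyphenoxy)phenol (target), via 5-bromo acid 17 (not isolated)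
Conditions: Br2 (2.1 equiv), NaOAc (2.5 equiv), AcOH/H2O 3:1, 20 → 50 °C; aq Na2S2O3
Reagents that add atoms: bromine, BrBr
Why: Electrophilic bromination para to the phenol OH gives 17, and ipso attack at the carboxyl-bearing ortho carbon with loss of CO2 (bromodecarboxylation of a salicylic acid) places the second bromine exactly where the carboxyl stood, while tribrominated ring A is too deactivated to react.

**Compound list**
1 | guaiacol (2-methoxyphenol) | COc1ccccc1O | starting material
2 | 2,3,4-tribromo-6-methoxyphenol | COc1cc(Br)c(Br)c(Br)c1O | intermediate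
3 | methyl bromoacetate | COC(=O)CBr | starting material
4 | methyl 2-(2,3,4-tribromo-6-methoxyphenoxy)acetate | COC(=O)COc1c(OC)cc(Br)c(Br)c1Br | intermediate
5 | methyl acetate | COC(C)=O | starting material
6 | lithium enolate of methyl acetate (lithium 1-methoxyethen-1-olate) | [Li]OC(=C)OC | intermediate
7 | lithium (Z)-enolate of keto ester 8 (chelated) | COC(=O)/C=C(\O[Li])COc1c(OC)cc(Br)c(Br)c1Br | intermediate
8 | methyl 3-oxo-4-(2,3,4-tribromo-6-methoxyphenoxy)butanoate | COC(=O)CC(=O)COc1c(OC)cc(Br)c(Br)c1Br | intermediate
9 | methyl (2Z)-4-(2,3,4-tribromo-6-methoxyphenoxy)-3-(trimethylsilyloxy)but-2-enoate (Z drawn; E/Z mixture usable) | COC(=O)/C=C(\O[Si](C)(C)C)COc1c(OC)cc(Br)c(Br)c1Br | intermediate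
10 | lithium (1Z,3E)-1-methoxy-4-(2,3,4-tribromo-6-methoxyphenoxy)-3-(trimethylsilyloxy)buta-1,3-dien-1-olate (one geometry drawn) | CO/C(O[Li])=C\C(O[Si](C)(C)C)=C/Oc1c(OC)cc(Br)c(Br)c1Br | intermediate
11 | (1E,3E)-1-methoxy-4-(2,3,4-tribromo-6-methoxyphenoxy)-1,3-bis(trimethylsilyloxy)buta-1,3-diene (one geometry drawn; mixture usable) | CO/C(O[Si](C)(C)C)=C\C(O[Si](C)(C)C)=C/Oc1c(OC)cc(Br)c(Br)c1Br | intermediate
12 | 1,1,3,3-tetramethoxypropane | COC(OC)CC(OC)OC | starting material
13 | methyl (2Z)-5,7,7-trimethoxy-4-(2,3,4-tribromo-6-methoxyphenoxy)-3-(trimethylsilyloxy)hept-2-enoate (racemic diastereomer mixture at C4 and C5, both centres lost on aromatisation) | COC(=O)/C=C(\O[Si](C)(C)C)C(Oc1c(OC)cc(Br)c(Br)c1Br)C(OC)CC(OC)OC | intermediate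
14 | methyl 2-hydroxy-3-(2,3,4-tribromo-6-methoxyphenoxy)benzoate | COC(=O)c1cccc(Oc2c(OC)cc(Br)c(Br)c2Br)c1O | intermediate
15 | disodium 2-oxido-3-(2,3,4-tribromo-6-methoxyphenoxy)benzoate | [Na+].[Na+].[O-]C(=O)c1cccc(Oc2c(OC)cc(Br)c(Br)c2Br)c1[O-] | intermediate
16 | 2-hydroxy-3-(2,3,4-tribromo-6-methoxyphenoxy)benzoic acid | OC(=O)c1cccc(Oc2c(OC)cc(Br)c(Br)c2Br)c1O | intermediate
17 | 5-bromo-2-hydroxy-3-(2,3,4-tribromo-6-methoxyphenoxy)benzoic acid | OC(=O)c1cc(Br)cc(Oc2c(OC)cc(Br)c(Br)c2Br)c1O | intermediate
18 | 2,4-dibromo-6-(2,3,4-tribromo-6-methoxyphenoxy)phenol | COc1cc(Br)c(Br)c(Br)c1Oc1cc(Br)cc(Br)c1O | target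

**Totals**
Total step count: 8. Longest linear sequence: 8 steps (1 → 18).

**Three steps most likely to fail**

Step 5. The amide base could metalate the ring A C–H that lies between OMe and Br, leading to halogen migration. Fallback without strong base or silyl dienes: setting out from 8, condense with N-[3-(dimethylamino)prop-2-en-1-ylidene]-N-methylmethanaminium chloride (NaOMe, MeOH, 0 → 20 °C). This Knoevenagel-type condensation at the doubly activated carbon gives methyl (2E,4E)-5-(dimethylamino)-2-[2-(2,3,4-tribromo-6-methoxyphenoxy)acetyl]penta-2,4-dienoate F1 (C2=C3 geometry immaterial). Warming with KOtBu in THF (20 → 60 °C) enolises the aryloxy-bearing methylene, and 6π-electrocyclisation with loss of dimethylamine gives the salicylate. The route is rejoined at 14.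

Step 6. The first aldol must take place at the diene terminus, which carries the bulky 2,6-disubstituted aryloxy group, so the cyclocondensation may stall or give low yield. Fallback by a Michael/aldol ring construction that makes the first C–C bond at the unhindered carbon: setting out from 8, NEt3-catalysed Michael addition to acrolein (MeCN, 0 °C) gives racemic methyl 5-oxo-2-[2-(2,3,4-tribromo-6-methoxyphenoxy)acetyl]pentanoate F2. Acid-catalysed intramolecular aldol condensation (p-TsOH, toluene, Dean–Stark) closes ring B to racemic methyl 2-oxo-3-(2,3,4-tribromo-6-methoxyphenoxy)cyclohex-3-ene-1-carboxylate F3. Dehydrogenation with DDQ (1,4-dioxane, 80 °C) aromatises it, and the route is rejoined at 14.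

Step 8. Ipso-bromodecarboxylation may be slow, or may compete with over-bromination of ring B. Fallback that separates the two events: setting out from 16, protodecarboxylation with Ag2CO3 (10 mol %) and catalytic AcOH in DMSO at 120 °C gives 2-(2,3,4-tribromo-6-methoxyphenoxy)phenol F4. Ordinary OH-directed ortho/para dibromination with NBS (2.05 equiv, MeCN, 0 → 20 °C) then gives the target, arriving at 18.

**Further compounds**
F1 | step 5 | methyl (2E,4E)-5-(dimethylamino)-2-[2-(2,3,4-tribromo-6-methoxyphenoxy)acetyl]penta-2,4-dienoate | COC(=O)/C(=C/C=C/N(C)C)C(=O)COc1c(OC)cc(Br)c(Br)c1Br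
F2 | step 6 | methyl 5-oxo-2-[2-(2,3,4-tribromo-6-methoxyphenoxy)acetyl]pentanoate (racemic, labile centre) | COC(=O)C(CCC=O)C(=O)COc1c(OC)cc(Br)c(Br)c1Br
F3 | step 6 | methyl 2-oxo-3-(2,3,4-tribromo-6-methoxyphenoxy)cyclohex-3-ene-1-carboxylate (racemic, labile centre) | COC(=O)C1CCC=C(Oc2c(OC)cc(Br)c(Br)c2Br)C1=O
F4 | step 8 | 2-(2,3,4-tribromo-6-methoxyphenoxy)phenol | COc1cc(Br)c(Br)c(Br)c1Oc1ccccc1O
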